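The ratio of target standing to starting material gone reads 0.567 at 12.0 s and 0.557 at 25.0 s in the north-east run, and two chemists dispute what that ratio means for this same flask at 3.0 min.

| flask | starting material | remark | time |
|---|---|---|---|
| north-east | 1 mM | the very flask that is asked about, followed so far |  |
| flask | 1.0 mM |  | 3.0 min |

north-east run (percent of the starting material charged)

| time / s | starting material / % | target / % |
|---|---|---|
| 12.0 | 18.3 | 46.3 |
| 25.0 | 2.8 | 54.1 |
| 40.0 | 0.5 | 55.6 |
| 50.0 | 0.1 | 56.0 |
| 60.0 | 0.1 | 55.7 |
| 80.0 | 0.1 | 56.0 |

(scatter of a reading: 0.3 percentage points)

- the reaction counts as stopped when no species that holds the starting material changes by six tenths of a point or more over the second half of the time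

1. at 3.0 min, what has stopped the reaction, if anything has (it is still moving / forward and back rates have come level / all of the starting material has reacted)
2. part of the starting material gone at 3.0 min
3. the target standing at 3.0 min, as a percentage of the starting material charged
4. amount of target if the flask were left three thousand times as long, in percent of the starting material charged

The first chemist holds to one plain first-order step: from the fall of the starting material she reads a rate constant of 0.142 /s, so that 3.0 min spans 25.6 lifetimes, and she expects target to reach >99.9% of the charge, taking the shortfall in the readings for material still on its way.

The second chemist follows one molecule to a fork instead, and from the last three readings takes its chance of standing as target once it has left the starting material, 0.560, which she calls the keep share, the fraction of target standing per fraction of starting material gone, the usual selectivity.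

Against the first view she sets the target's drift of 0.4 percentage points between 40.0 s and 80.0 s in the north-east run, beside a scatter of 0.3 points, which is no climb toward the full charge.

I side with the second chemist: the keep share times the fraction gone gives 56.0% at 3.0 min, and I carry the same figure to the long wait, though the readings end at 80.0 s.

The forecast says all of the starting material has reacted, with 99.9% gone and target 55.9% (55.2% to 56.4%), close to my figure, and 56% (45% to 60%) after the long wait, reasoning “so it should still be about 56% at 3 min”.

The simulation gives all of the starting material has reacted at 3.0 min, with 100% gone, target 55.8%, and 55.8% after the long wait; the plain first-order fit puts target at >99.9%, so the first view keeps its region, the starting material, and loses the target.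

    starting material → target (k = 0.140 /s)
    starting material → side product (k = 0.00180 /s)
    target ⇌ isomer of the product (K = 0.770, k = 0.810 /s)

In this flask the step to target uses starting material 78 times as fast as the step to side product, while the exchange of target with isomer of the product has a backward turnover of 99.5% of its forward one up to 3.0 min, and the two chances multiplied, that of taking the step to target and that of standing as target rather than as isomer of the product, give 0.558. For the neighbour flask, charged with 0.40 mM, the keep share of 0.560 read in the north-east run gives 56.0% of its charge as target, and that neighbour flask holds target at 55.8% of its charge and isomer of the product at 43.0% at 3.00 min.

All runs were generated by integration for an exercise, and the scatter is random.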